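## Analysis of the target

The target is a C15 dibromo ether in which a 7‑oxabicyclo[2.2.1]heptane (C1 with a methyl group, C2 with bromine, C3, bridgehead C4, C5, C6, bridging O7) is joined through C4 to C1′ of a 4‑bromo‑3,3‑dimethylcyclohexane (C3′ gem‑dimethyl, C4′ bromine). It has five stereocentres: C1 (R), C2 (R) and C4 (S) in the bicycle, C1′ (S) and C4′ (S) in the cyclohexane. The bridge holds O7 on one face at C1 and C4 and the C2 bromine is endo, anti to O7, so C1 and C2 follow from C4 once the ether is closed by anti addition across a C1=C2 alkene. The cyclohexane substituents are trans and both equatorial, and this pair is insulated from the bicycle by the C4–C1′ single bond, so each half needs its own absolute control. Both bromides are secondary; C4′–Br is neopentyl‑type (next to quaternary C3′), cannot be introduced reliably by substitution, is open to elimination, and in 4‑bromo ketone intermediates to 1,3‑elimination through the enolate. The hard points are the fully substituted C4, whose two CH2 arms (C3 and C5) differ only one atom further out, and the C1′/C4′ relationship, which is only weakly biased because ring inversion keeps the C1′ substituent equatorial in either epimer. The strategy rests on C4: a tetracoordinate boron ate complex can deliver its substituents as chemically different groups, with O7 coming from the C–B bond, the C5 arm as the migrating group, the C3 arm from the alkene terminus plus an external electrophile, and C1′ already on the alkene.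

## Retrosynthetic reasoning

**20 to 19.** The O7–C1 and C2–Br bonds are cut together. Closing the ether by transannular attack of the C4 hydroxyl on a bromonium ion of cyclohexenol 19 can only place oxygen on its own face at the tertiary C1 and bromine anti at C2. The second bromide therefore arrives last and its configuration is a consequence of C4. The forward step needs the bromonium ion on the face opposite the hydroxyl.

**19 to 18.** The C1=C2 alkene is cut by ring‑closing metathesis to dienol 18. This is only possible because the two arms on C4 are different (allyl and 3‑methylbut‑3‑enyl), so the ring alkene can form on one side only and C4 is a defined stereocentre. The forward step has to join a monosubstituted and a 1,1‑disubstituted alkene.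

**18 to 17.** The C4–O bond is traced to the C4–B bond of the tertiary boronic ester 17. Oxidation with retention puts oxygen on the face boron occupied.

**17 to 12, 14 and 15 (key).** C4–C5 and C3–C2 are cut in one operation. C4 is the boron‑bearing alkene carbon of alkenyl boronate 12, C5 arrives as the migrating group of organolithium 14, and C3 is the alkene terminus that is joined to vinyl bromide 15. Cutting here gives C4 its two nearly identical arms as different groups by construction and sets the stereocentre with a chiral catalyst rather than with the remote cyclohexane. The forward reaction must favour the metallate shift over plain alkenyl transfer and leave the alkyl bromide alone.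

**12 to 10 and 11, 10 to 8, 8 to 7.** The C–B bond of 12 comes from the C–Br bond of bromoalkene 10 and diboron 11. The bromoalkene comes from alkyne 8 by Markovnikov bromoboration and protonolysis, and the alkyne from aldehyde 7 by one‑carbon homologation. A direct borylation of the alkyne is avoided because its regiochemistry is not dependable with a branched alkyl substituent.

**7 to 6 to 5.** The C1′–CHO bond is cut back to ketone 5 through enol ether 6. C1′ becomes a stereocentre here and, being α to the aldehyde, is adjusted by equilibration and separation.

**5 to 4 to 3 to 1.** The absolute configuration at C4′ is taken by resolving racemic ketone 4. The ring bond C2′–C3′ and the C4′–Br bond are cut together, back to enol acetate 3 of sulcatone 1, because a bromonium‑induced cyclisation makes the neopentyl‑type bromide without a substitution step.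

**14 to 13.** The organolithium is made from bromide 13 by reductive lithiation.

## Alternatives that were turned down

**Alternative 1:** The cyclohexane is made last. C2′–C3′ and C4′–Br are cut, leading to the oxabicyclic 1,5‑diene A2. In the forward step a bromonium donor attacks the prenyl alkene of A2, the 1,1‑disubstituted alkene closes the ring 6‑endo through a chair, and proton loss gives cyclohexene A1.
- For: it is convergent and biomimetic, it makes the neopentyl bromide and the ring in one late step, and it never handles a base‑sensitive 4‑bromo ketone. On these points it is stronger than the chosen route.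
- Against: the bromonium ion forms five bonds away from the nearest stereocentre, so C4′ is formed without control. The C1′ cation sits next to the oxygen‑bearing C4, which invites fragmentation or oxygen participation. C1′–H must then be set by reducing the ring alkene of A1, with no facial bias from the nearly symmetric ring and with two C–Br bonds at risk.
- Comparison: two stereocentres stay uncontrolled at the end, where separation costs most. The chosen strategy fixes C4′ at the first ring‑forming stage, where resolution is cheap, and sets C4 with a catalyst.

**Alternative 2:** C4–C5 and C1–C6 are cut by a retro‑[4+2]. In the forward step bromofuran A4 and acrylate A5 combine under Lewis acid catalysis to the oxabicycloheptene A3.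
- For: both C–O bonds of the bridge and the bromine position are already in the furan, the bicycle forms in one step, and exo‑face reduction of the vinyl bromide could give the endo bromide. It is more direct to the bicycle than the chosen route.
- Against: a 2,5‑disubstituted furan with a bulky secondary alkyl group and a deactivating bromine is a poor, reversible diene. Regio‑ and endo/exo mixtures are expected. The furan faces are distinguished only by the remote cyclohexane, so the absolute configuration of C1 and C4 is uncontrolled. The ester then has to be removed and the vinyl bromide reduced without hydrogenolysis.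
- Comparison: the cycloaddition saves steps in ring construction but needs several corrective steps and gives no control at the bridgeheads. The chosen strategy sets C4 by catalyst and lets C1 and C2 follow.

**Alternative 3:** C4–C3 and C4–C5 are both cut from one ester carbon. In the forward step di‑Grignard reagent A8 adds twice to ester A7 and closes the methylidenecyclohexanol A6.
- For: it is the shortest assembly of the skeleton, uses robust organomagnesium chemistry without a transition metal, and the key step has no stereochemical issue because the carbinol carbon of A6 is not yet a stereocentre. On step count and simplicity it is stronger.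
- Against: C4 becomes a stereocentre only when the exocyclic alkene is moved into the ring towards one of two constitutionally identical arms. That needs a desymmetrising isomerisation controlled by a remote centre or a chiral catalyst, on a tertiary alcohol that ionises easily under acid.
- Comparison: the decisive stereocentre rests on the least certain step. The chosen strategy distinguishes the two arms as they are attached, so metathesis can place the alkene on one side only.

Key step: step 10

Assumption: the sense of induction of the ketoreductase (step 3) and of the ferrocenyl bisphosphine (step 10) cannot be predicted with certainty; both antipodal catalysts are obtainable, and the descriptors below state the stereoisomer that is required.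

## Route

Step 1
Reactants: 1 6-methylhept-5-en-2-one (sulcatone)
Product: 3 6-methylhepta-1,5-dien-2-yl acetate, via lithium 6-methylhepta-1,5-dien-2-olate 2 (not isolated)
Conditions: LiN(i-Pr)2, THF, −78 °C (ketone added to base); then Ac2O, −78 → 0 °C
Reagents that add atoms: acetic anhydride, CC(=O)OC(C)=O
Why: Kinetic deprotonation at the methyl group and O‑acylation of the lithium enolate give the terminal enol acetate. An enol ester is used instead of a silyl enol ether because it is less nucleophilic towards electrophilic bromine than the trisubstituted alkene, yet still terminates a cation–alkene cyclisation at carbon.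

Step 2
Reactants: 3 6-methylhepta-1,5-dien-2-yl acetate
Product: 4 rac-4-bromo-3,3-dimethylcyclohexan-1-one
Conditions: Et2SBr·SbCl5Br (1.1 equiv), MeNO2, −25 °C; aq NaHCO3/Na2SO3
Reagents that add atoms: bromodiethylsulfonium bromopentachloroantimonate, CC[S+](Br)CC.Cl[Sb-](Cl)(Cl)(Cl)(Cl)Br
Why: Bromonium‑induced cation–alkene cyclisation: the bromonium ion should form at the more electron‑rich trisubstituted alkene, the CH2 terminus of the enol acetate opens it at the tertiary carbon through a chair (6‑endo), and the acyloxycarbenium ion loses its acetyl group to give the ketone. The neopentyl‑type C–Br bond is made without a substitution step; no stereocontrol is attempted and the product is racemic.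

Step 3
Reactants: 4 rac-4-bromo-3,3-dimethylcyclohexan-1-one
Product: 5 (4S)-4-bromo-3,3-dimethylcyclohexan-1-one
Conditions: ketoreductase (chosen from a commercial panel for reduction of the 4R enantiomer), NADP+ (cat.), i-PrOH, phosphate buffer pH 7, 30 °C, stopped just past half conversion; chromatography
Reagents that add atoms: none
Why: Enzymatic kinetic resolution by enantioselective carbonyl reduction. The two enantiomers present the gem‑dimethyl flank and the ring pucker to the active site as mirror images, so the 4R ketone should be reduced and the 4S ketone recovered.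

Step 4
Reactants: 5 (4S)-4-bromo-3,3-dimethylcyclohexan-1-one
Product: 6 (1S)-1-bromo-4-(methoxymethylidene)-2,2-dimethylcyclohexane (E/Z mixture)
Conditions: Ph3P(CH2OMe)Cl, KN(SiMe3)2, THF, 0 °C; then 5, −78 → 0 °C
Reagents that add atoms: (methoxymethyl)triphenylphosphonium chloride, COC[P+](c1ccccc1)(c1ccccc1)c1ccccc1.[Cl-]
Why: Wittig methoxymethylenation of an unhindered cyclohexanone. Adding the ketone to the preformed ylide at low temperature keeps enolisation, and with it 1,3‑elimination of the 4‑bromide, behind carbonyl addition.

Step 5
Reactants: 6 (1S)-1-bromo-4-(methoxymethylidene)-2,2-dimethylcyclohexane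
Product: 7 (1S,4S)-4-bromo-3,3-dimethylcyclohexane-1-carbaldehyde
Conditions: 2 M HCl, THF, rt; then DBU (0.2 equiv), CH2Cl2, rt; chromatography, the C1 epimer returned to the DBU equilibration
Reagents that add atoms: water, O
Why: Enol ether hydrolysis followed by base‑mediated epimerisation at C1. In both epimers the formyl‑bearing carbon stays equatorial (an axial group there would be syn‑axial to a ring methyl), so they differ only in an equatorial (trans) or axial (cis) bromine. The trans aldehyde should predominate, but only moderately, hence separation and recycling.

Step 6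
Reactants: 7 (1S,4S)-4-bromo-3,3-dimethylcyclohexane-1-carbaldehyde
Product: 8 (1S,4S)-1-bromo-4-ethynyl-2,2-dimethylcyclohexane
Conditions: dimethyl (1-diazo-2-oxopropyl)phosphonate (1.5 equiv), K2CO3, MeOH, 0 °C
Reagents that add atoms: dimethyl (1-diazo-2-oxopropyl)phosphonate, COP(=O)(OC)C(=[N+]=[N-])C(C)=O
Why: Ohira–Bestmann homologation (Seyferth–Gilbert type). It is run cold with excess reagent so that alkyne formation outpaces epimerisation of the α‑branched aldehyde; once the alkyne is formed, C1′ is fixed.

Step 7
Reactants: 8 (1S,4S)-1-bromo-4-ethynyl-2,2-dimethylcyclohexane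
Product: 10 (1S,4S)-1-bromo-4-(1-bromoethenyl)-2,2-dimethylcyclohexane, via the B-(2-bromoalkenyl)-9-BBN adduct 9 (not isolated)
Conditions: B-bromo-9-BBN, CH2Cl2, 0 °C; then AcOH, rt
Reagents that add atoms: 9-bromo-9-borabicyclo[3.3.1]nonane, BrB1C2CCCC1CCC2
Why: Bromoboration of the terminal alkyne places bromine on the internal carbon and boron on the terminus by syn addition, and protonolysis of the C–B bond gives the 2‑bromo‑1‑alkene. This two‑step path to the internal boronate replaces a copper‑catalysed protoboration, whose boron regiochemistry is not dependable for an α‑branched alkyl alkyne.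

Step 8
Reactants: 10 (1S,4S)-1-bromo-4-(1-bromoethenyl)-2,2-dimethylcyclohexane; 11 bis(pinacolato)diboron
Product: 12 2-{1-[(1S,4S)-4-bromo-3,3-dimethylcyclohexyl]ethenyl}-4,4,5,5-tetramethyl-1,3,2-dioxaborolane
Conditions: PdCl2(PPh3)2 (3 mol%), PPh3 (6 mol%), KOPh, toluene, 50 °C
Reagents that add atoms: none
Why: Miyaura borylation of the alkenyl bromide. Zerovalent palladium with triarylphosphine ligands inserts into the C(sp2)–Br bond only, and phenoxide is mild enough not to eliminate the hindered secondary alkyl bromide.

Step 9
Reactants: 13 4-bromo-2-methylbut-1-ene
Product: 14 3-methylbut-3-enyllithium (ethereal solution, titrated and used directly)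
Conditions: Li (1% Na), Et2O, −10 °C
Reagents that add atoms: lithium, [Li]
Why: Reductive lithiation of a primary alkyl bromide with lithium metal; the homoallylic organolithium does not cyclise. The lithium bromide formed with it is dealt with by the halide scavenger in step 10.

Step 10
Reactants: 12 2-{1-[(1S,4S)-4-bromo-3,3-dimethylcyclohexyl]ethenyl}-4,4,5,5-tetramethyl-1,3,2-dioxaborolane; 14 3-methylbut-3-enyllithium; 15 vinyl bromide
Product: 17 2-{(4R)-4-[(1S,4S)-4-bromo-3,3-dimethylcyclohexyl]-7-methylocta-1,7-dien-4-yl}-4,4,5,5-tetramethyl-1,3,2-dioxaborolane, via the lithium alkenyl(homoallyl)borate complex 16 (not isolated)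
Conditions: 12 + 14, Et2O/THF, −78 °C → rt; then Pd(OAc)2 (3 mol%), (Sp,Sp)-MandyPhos (3.6 mol%), NaOTf (2.5 equiv), 15 (1.5 equiv, THF solution), THF, 60 °C, sealed vessel
Reagents that add atoms: none
Why: The organolithium adds to the boron of 12 to give the tetracoordinate borate 16. Pd(OAc)2 and the ferrocenyl bisphosphine are reduced in the flask to zerovalent palladium, which inserts into the C–Br bond of vinyl bromide; NaOTf removes bromide as NaBr so that the cationic vinyl–palladium species (divalent palladium) can bind the alkene of 16. Binding triggers a 1,2‑metallate shift in which the homoallyl group moves from boron to the α‑carbon (C4–C5) anti to palladium, and reductive elimination then joins the former CH2 terminus to the vinyl group (C3–C2) and returns zerovalent palladium. The closest known reaction type is the palladium‑catalysed enantioselective conjunctive cross‑coupling of α‑substituted alkenylboron ate complexes to tertiary boronic esters; no ring closes in this step. The one new stereocentre, C4, is set by the alkene face that the chiral palladium complex binds, the shift itself being stereospecific, and the ligand antipode is chosen to give 4R. The neighbouring C1′ is flanked by two ring CH2 groups of similar size, so substrate bias should be small and catalyst control should hold in either pairing. The step needs the metallate shift to beat direct alkenyl transfer (helped by the α‑substituent and the pinacol ligand), it cannot suffer β‑hydride elimination because the β‑carbon of the alkylpalladium intermediate is quaternary, and the hindered secondary C–Br bond should be inert to zerovalent palladium with a bisphosphine.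

Step 11
Reactants: 17 2-{(4R)-4-[(1S,4S)-4-bromo-3,3-dimethylcyclohexyl]-7-methylocta-1,7-dien-4-yl}-4,4,5,5-tetramethyl-1,3,2-dioxaborolane
Product: 18 (4S)-4-[(1S,4S)-4-bromo-3,3-dimethylcyclohexyl]-7-methylocta-1,7-dien-4-ol
Conditions: NaBO3·4H2O, THF/H2O (1:1), rt
Reagents that add atoms: sodium perborate tetrahydrate (NaBO3·4H2O), [Na+].[Na+].O[B-]1(O)OO[B-](O)(O)OO1.O.O.O.O.O.O
Why: Oxidation of the tertiary C–B bond by 1,2‑migration of carbon from boron to peroxide oxygen, which goes with retention; the descriptor changes from 4R to 4S only because oxygen outranks the carbon substituents whereas boron does not. Perborate is mild enough for the secondary bromide.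

Step 12
Reactants: 18 (4S)-4-[(1S,4S)-4-bromo-3,3-dimethylcyclohexyl]-7-methylocta-1,7-dien-4-ol
Product: 19 (1S)-1-[(1S,4S)-4-bromo-3,3-dimethylcyclohexyl]-4-methylcyclohex-3-en-1-ol
Conditions: second-generation Grubbs catalyst (3 mol%), CH2Cl2 (0.01 M), 40 °C
Reagents that add atoms: none
Why: Ring‑closing metathesis of the monosubstituted onto the 1,1‑disubstituted alkene gives the six‑membered trisubstituted alkene with loss of ethene. Because the two arms were installed as different groups, the alkene can only lie between the future C2 and C1.

Step 13
Reactants: 19 (1S)-1-[(1S,4S)-4-bromo-3,3-dimethylcyclohexyl]-4-methylcyclohex-3-en-1-ol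
Product: 20 (1R,2R,4S)-2-bromo-4-[(1S,4S)-4-bromo-3,3-dimethylcyclohexyl]-1-methyl-7-oxabicyclo[2.2.1]heptane
Conditions: NBS, CH2Cl2, −20 → 0 °C, dark
Reagents that add atoms: N-bromosuccinimide, O=C1CCC(=O)N1Br
Why: Transannular bromoetherification: the bromonium ion on the alkene face opposite the hydroxyl is opened at the tertiary C1 by the C4 oxygen through a boat (Markovnikov, anti), which closes the oxygen bridge and leaves the C2 bromine anti to O7. C1 and C2 are thus dictated by C4; the bromonium ion on the hydroxyl face cannot cyclise and is expected to revert by bromine transfer.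

## Compound list

1 | 6-methylhept-5-en-2-one (sulcatone) | CC(=O)CCC=C(C)C | starting material
2 | lithium 6-methylhepta-1,5-dien-2-olate | [Li+].[O-]C(=C)CCC=C(C)C | intermediate (not isolated)
3 | 6-methylhepta-1,5-dien-2-yl acetate | CC(=O)OC(=C)CCC=C(C)C | intermediate
4 | rac-4-bromo-3,3-dimethylcyclohexan-1-one | CC1(C)CC(=O)CCC1Br | intermediate
5 | (4S)-4-bromo-3,3-dimethylcyclohexan-1-one | CC1(C)CC(=O)CC[C@@H]1Br | intermediate
6 | (1S)-1-bromo-4-(methoxymethylidene)-2,2-dimethylcyclohexane (E/Z mixture) | CC1(C)CC(=COC)CC[C@@H]1Br | intermediate
7 | (1S,4S)-4-bromo-3,3-dimethylcyclohexane-1-carbaldehyde | CC1(C)C[C@@H](C=O)CC[C@@H]1Br | intermediate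
8 | (1S,4S)-1-bromo-4-ethynyl-2,2-dimethylcyclohexane | CC1(C)C[C@@H](C#C)CC[C@@H]1Br | intermediate
9 | 9-{(Z)-2-bromo-2-[(1S,4S)-4-bromo-3,3-dimethylcyclohexyl]ethenyl}-9-borabicyclo[3.3.1]nonane | CC1(C)C[C@@H](/C(Br)=C/B2C3CCCC2CCC3)CC[C@@H]1Br | intermediate (not isolated)
10 | (1S,4S)-1-bromo-4-(1-bromoethenyl)-2,2-dimethylcyclohexane | CC1(C)C[C@@H](C(Br)=C)CC[C@@H]1Br | intermediate
11 | bis(pinacolato)diboron | CC1(C)OB(OC1(C)C)B1OC(C)(C)C(C)(C)O1 | starting material
12 | 2-{1-[(1S,4S)-4-bromo-3,3-dimethylcyclohexyl]ethenyl}-4,4,5,5-tetramethyl-1,3,2-dioxaborolane | CC1(C)C[C@@H](C(=C)B2OC(C)(C)C(C)(C)O2)CC[C@@H]1Br | intermediate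
13 | 4-bromo-2-methylbut-1-ene | CC(=C)CCBr | starting material
14 | 3-methylbut-3-enyllithium | [Li]CCC(C)=C | intermediate
15 | vinyl bromide (bromoethene) | C=CBr | starting material
16 | lithium {1-[(1S,4S)-4-bromo-3,3-dimethylcyclohexyl]ethenyl}(3-methylbut-3-enyl)(pinacolato)borate | [Li+].CC1(C)C[C@@H](C(=C)[B-]2(CCC(C)=C)OC(C)(C)C(C)(C)O2)CC[C@@H]1Br | intermediate (not isolated)
17 | 2-{(4R)-4-[(1S,4S)-4-bromo-3,3-dimethylcyclohexyl]-7-methylocta-1,7-dien-4-yl}-4,4,5,5-tetramethyl-1,3,2-dioxaborolane | CC1(C)C[C@@H]([C@@](B2OC(C)(C)C(C)(C)O2)(CC=C)CCC(C)=C)CC[C@@H]1Br | intermediate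
18 | (4S)-4-[(1S,4S)-4-bromo-3,3-dimethylcyclohexyl]-7-methylocta-1,7-dien-4-ol | CC1(C)C[C@@H]([C@@](O)(CC=C)CCC(C)=C)CC[C@@H]1Br | intermediate
19 | (1S)-1-[(1S,4S)-4-bromo-3,3-dimethylcyclohexyl]-4-methylcyclohex-3-en-1-ol | CC1(C)C[C@@H]([C@@]2(O)CC=C(C)CC2)CC[C@@H]1Br | intermediate
20 | (1R,2R,4S)-2-bromo-4-[(1S,4S)-4-bromo-3,3-dimethylcyclohexyl]-1-methyl-7-oxabicyclo[2.2.1]heptane | CC1(C)C[C@@H]([C@@]23CC[C@@](C)(O2)[C@H](Br)C3)CC[C@@H]1Br | target

## Step count and least certain steps

Total step count: 13. Longest linear sequence: 12 steps (steps 1–8 and 10–13, from 1); step 9 is a one‑step side branch.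

**Step 10 (key step).** The α‑cyclohexyl group next to boron may slow binding of the chiral palladium complex to the alkene of 16. Alkenyl transfer to palladium or bromide inhibition could then overtake the metallate shift, or face discrimination could erode. The fallback sets out from aldehyde 7 and returns at alcohol 18. Organolithium 14 is added to 7 (Et2O, −78 °C) to give 1-[(1S,4S)-4-bromo-3,3-dimethylcyclohexyl]-4-methylpent-4-en-1-ol F1 as a mixture of carbinol epimers. Dess–Martin oxidation gives 1-[(1S,4S)-4-bromo-3,3-dimethylcyclohexyl]-4-methylpent-4-en-1-one F2. A catalytic asymmetric allylboration of this ketone (allylboronic ester, chiral 3,3′‑disubstituted binaphthol catalyst) gives 18; its C4 epimer is a diastereomer and can be separated.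

**Step 2.** Electrophilic bromine may be taken up by the enol acetate alkene instead of the trisubstituted alkene, or the tertiary cation may lose a proton before the ring closes. The fallback sets out from 1 and returns at 4; it replaces the bromonium ion by an epoxide as initiator. Buffered peracid epoxidation of 1 gives 4-(3,3-dimethyloxiran-2-yl)butan-2-one F3. Kinetic enol silylation (LiN(i-Pr)2, t-BuMe2SiCl) gives tert-butyl{[4-(3,3-dimethyloxiran-2-yl)but-1-en-2-yl]oxy}dimethylsilane F4. Cyclisation promoted by MeAlCl2 (CH2Cl2, −78 °C) gives rac-4-hydroxy-3,3-dimethylcyclohexan-1-one F5, and an Appel bromination (PPh3, CBr4) gives 4. The substitution at the neopentyl‑type carbinol is the weak point of this fallback, which is why it is not the main route.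

**Step 3.** The enzyme may not distinguish the enantiomers well enough, since they differ only at a centre remote from the carbonyl. The fallback sets out from 4 and returns at 5. Ketalisation with (1R,2R)-1,2-diphenylethane-1,2-diol (pyridinium p‑toluenesulfonate, benzene, water removal) gives two diastereomeric ketals. (2R,3R,8S)-8-bromo-7,7-dimethyl-2,3-diphenyl-1,4-dioxaspiro[4.5]decane F6 is separated by crystallisation or chromatography and hydrolysed (aq HCl, acetone) to 5.

**Step 5.** The equilibrium may favour the trans aldehyde only slightly, and the aldehyde may re‑epimerise during chromatography. The fallback sets out from enol ether 6 and returns at 7. After hydrolysis the crude epimeric aldehydes are reduced with NaBH4, and the configurationally stable alcohols are separated to give [(1S,4S)-4-bromo-3,3-dimethylcyclohexyl]methanol F7. Dess–Martin oxidation under non‑epimerising conditions gives 7; the C1 epimer is oxidised, re‑equilibrated with DBU and reduced again.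

**Step 13.** The bromonium ion may form on the hydroxyl face and be drained by intermolecular capture or allylic bromination instead of reverting. The fallback sets out from 19 and returns at 20. Silylation (Et3SiCl, imidazole) gives {[(1S)-1-[(1S,4S)-4-bromo-3,3-dimethylcyclohexyl]-4-methylcyclohex-3-en-1-yl]oxy}triethylsilane F8. The bulky silyl ether should direct the bromonium ion to the opposite face, and its oxygen closes the bridge with loss of the silyl group on treatment with NBS in MeCN.

## Further compounds

F1 | step 10 | 1-[(1S,4S)-4-bromo-3,3-dimethylcyclohexyl]-4-methylpent-4-en-1-ol (carbinol epimers) | CC1(C)C[C@@H](C(O)CCC(C)=C)CC[C@@H]1Br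
F2 | step 10 | 1-[(1S,4S)-4-bromo-3,3-dimethylcyclohexyl]-4-methylpent-4-en-1-one | CC1(C)C[C@@H](C(=O)CCC(C)=C)CC[C@@H]1Br
F3 | step 2 | 4-(3,3-dimethyloxiran-2-yl)butan-2-one (racemic) | CC(=O)CCC1OC1(C)C
F4 | step 2 | tert-butyl{[4-(3,3-dimethyloxiran-2-yl)but-1-en-2-yl]oxy}dimethylsilane (racemic) | C=C(CCC1OC1(C)C)O[Si](C)(C)C(C)(C)C
F5 | step 2 | rac-4-hydroxy-3,3-dimethylcyclohexan-1-one | CC1(C)CC(=O)CCC1O
F6 | step 3 | (2R,3R,8S)-8-bromo-7,7-dimethyl-2,3-diphenyl-1,4-dioxaspiro[4.5]decane | CC1(C)CC2(O[C@H](c3ccccc3)[C@@H](c3ccccc3)O2)CC[C@@H]1Br
F7 | step 5 | [(1S,4S)-4-bromo-3,3-dimethylcyclohexyl]methanol | CC1(C)C[C@@H](CO)CC[C@@H]1Br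
F8 | step 13 | {[(1S)-1-[(1S,4S)-4-bromo-3,3-dimethylcyclohexyl]-4-methylcyclohex-3-en-1-yl]oxy}triethylsilane | CC1(C)C[C@@H]([C@@]2(O[Si](CC)(CC)CC)CC=C(C)CC2)CC[C@@H]1Br
A1 | alternative 1 | (1R,2R,4S)-2-bromo-4-[(4S)-4-bromo-5,5-dimethylcyclohex-1-en-1-yl]-1-methyl-7-oxabicyclo[2.2.1]heptane | CC1(C)CC(=CC[C@@H]1Br)[C@@]23CC[C@@](C)(O2)[C@H](Br)C3
A2 | alternative 1 | (1R,2R,4S)-2-bromo-1-methyl-4-(6-methylhepta-1,5-dien-2-yl)-7-oxabicyclo[2.2.1]heptane | CC(C)=CCCC(=C)[C@@]12CC[C@@](C)(O1)[C@H](Br)C2
A3 | alternative 2 | 2,2,2-trifluoroethyl 6-bromo-4-[(1S,4S)-4-bromo-3,3-dimethylcyclohexyl]-1-methyl-7-oxabicyclo[2.2.1]hept-5-ene-2-carboxylate (endo ester, bridgeheads as in the target) | CC1(C)C[C@@H]([C@@]23C[C@H](C(=O)OCC(F)(F)F)[C@@](C)(O2)C(Br)=C3)CC[C@@H]1Br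
A4 | alternative 2 | 3-bromo-5-[(1S,4S)-4-bromo-3,3-dimethylcyclohexyl]-2-methylfuran | CC1(C)C[C@@H](c2cc(Br)c(C)o2)CC[C@@H]1Br
A5 | alternative 2 | 2,2,2-trifluoroethyl prop-2-enoate | C=CC(=O)OCC(F)(F)F
A6 | alternative 3 | 1-[(1S,4S)-4-bromo-3,3-dimethylcyclohexyl]-4-methylidenecyclohexan-1-ol | CC1(C)C[C@@H](C2(O)CCC(=C)CC2)CC[C@@H]1Br
A7 | alternative 3 | methyl (1S,4S)-4-bromo-3,3-dimethylcyclohexane-1-carboxylate | CC1(C)C[C@@H](C(=O)OC)CC[C@@H]1Br
A8 | alternative 3 | (3-methylidenepentane-1,5-diyl)bis(bromomagnesium) | Br[Mg]CCC(=C)CC[Mg]Br
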